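**Assumption:** the target has no stereocentre and no stereogenic double bond (the prenyl alkene carries two identical methyls), so it is one achiral compound and no enantiocontrol is needed.

**Retrosynthetic overview**
1. Target 15 comes from global MOM removal of the tris-MOM flavonol 14.
2. The pyranone ring C is the only ring made; it is closed last by Algar–Flynn–Oyamada oxidative cyclisation of the 2'-hydroxychalcone 12.
3. The key C–C bond (chalcone Cα–Cβ) comes from an intermolecular Claisen–Schmidt aldol condensation of acetophenone 3 with aldehyde 10.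
4. Ring A piece 3 comes from 4-methylresorcinol (Nencki acylation, selective MOM protection).
5. Ring B piece 10 comes from 3,4-dihydroxybenzaldehyde (selective 4-O-MOM, O-allylation, aromatic Claisen to C-2, MOM, cross-metathesis allyl → prenyl).

**Route**

Step 1
Reactants: 1 4-methylresorcinol
Product: 2 1-(2,4-dihydroxy-5-methylphenyl)ethan-1-one
Conditions: AcOH, anhydrous ZnCl2 (1.5 equiv), 140 °C, 2 h; then dilute HCl, recrystallise
Reagents that add atoms: acetic acid, CC(=O)O
Why: Nencki-type Friedel–Crafts acylation goes to the only unhindered position that is ortho to one OH and para to the other.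

Step 2
Reactants: 2 1-(2,4-dihydroxy-5-methylphenyl)ethan-1-one
Product: 3 1-[2-hydroxy-4-(methoxymethoxy)-5-methylphenyl]ethan-1-one
Conditions: MOMCl (1.2 equiv), K2CO3 (2 equiv), acetone, 0 °C to rt
Reagents that add atoms: chloromethyl methyl ether (MOMCl), COCCl
Why: Williamson-type O-alkylation takes the free 4-OH because the 2-OH is hydrogen-bonded to the ketone and much less nucleophilic.

Step 3
Reactants: 4 3,4-dihydroxybenzaldehyde
Product: 5 3-hydroxy-4-(methoxymethoxy)benzaldehyde
Conditions: MOMCl (1.05 equiv), K2CO3 (1.1 equiv), acetone, 0 °C to rt; chromatography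
Reagents that add atoms: chloromethyl methyl ether (MOMCl), COCCl
Why: Regioselective O-alkylation of the monoanion, which sits on the more acidic 4-OH (para to the formyl group).

Step 4
Reactants: 5 3-hydroxy-4-(methoxymethoxy)benzaldehyde
Product: 6 3-(allyloxy)-4-(methoxymethoxy)benzaldehyde
Conditions: allyl bromide (1.3 equiv), K2CO3 (2 equiv), DMF, rt to 50 °C
Reagents that add atoms: allyl bromide, C=CCBr
Why: Williamson ether synthesis on the one remaining phenol.

Step 5
Reactants: 6 3-(allyloxy)-4-(methoxymethoxy)benzaldehyde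
Product: 8 2-allyl-3-hydroxy-4-(methoxymethoxy)benzaldehyde, via ortho-dienone 7 (not isolated)
Conditions: N,N-diethylaniline, 190 °C, 6 h, Ar
Reagents that add atoms: none
Why: Aromatic Claisen [3,3] rearrangement can only go to C-2 because the other ortho position (C-4) is blocked, and the racemic sp3 centre of dienone 7 is erased on tautomerisation.

Step 6
Reactants: 8 2-allyl-3-hydroxy-4-(methoxymethoxy)benzaldehyde
Product: 9 2-allyl-3,4-bis(methoxymethoxy)benzaldehyde
Conditions: MOMCl (1.5 equiv), K2CO3 (2.5 equiv), DMF, 0 °C to rt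
Reagents that add atoms: chloromethyl methyl ether (MOMCl), COCCl
Why: O-alkylation of the phenoxide with the small, very reactive MOMCl is fast even at this flanked phenol.

Step 7
Reactants: 9 2-allyl-3,4-bis(methoxymethoxy)benzaldehyde
Product: 10 3,4-bis(methoxymethoxy)-2-(3-methylbut-2-en-1-yl)benzaldehyde
Conditions: Grubbs II (5 mol %), 2-methyl-2-butene/CH2Cl2 (1:1), 40 °C, sealed tube, 12 h
Reagents that add atoms: 2-methyl-2-butene, CC=C(C)C
Why: Olefin cross-metathesis with excess 2-methyl-2-butene turns the terminal allyl group into prenyl; aldehyde and MOM ethers are inert to the Ru carbene.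

Step 8
Reactants: 3 1-[2-hydroxy-4-(methoxymethoxy)-5-methylphenyl]ethan-1-one; 10 3,4-bis(methoxymethoxy)-2-(3-methylbut-2-en-1-yl)benzaldehyde
Product: 12 (E)-1-[2-hydroxy-4-(methoxymethoxy)-5-methylphenyl]-3-[3,4-bis(methoxymethoxy)-2-(3-methylbut-2-en-1-yl)phenyl]prop-2-en-1-one, via aldol adduct 11 (not isolated)
Conditions: KOH (50 % aq., 10 equiv), EtOH, 0 °C to rt, 36 h; then aq. NH4Cl to pH 6
Reagents that add atoms: none
Why: Claisen–Schmidt aldol condensation of the methyl ketone enolate with a non-enolisable aldehyde; E1cB dehydration of racemic 11 gives the conjugated E-enone, and all groups are base-stable.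

Step 9
Reactants: 12 (E)-1-[2-hydroxy-4-(methoxymethoxy)-5-methylphenyl]-3-[3,4-bis(methoxymethoxy)-2-(3-methylbut-2-en-1-yl)phenyl]prop-2-en-1-one
Product: 14 3-hydroxy-7-(methoxymethoxy)-6-methyl-2-[3,4-bis(methoxymethoxy)-2-(3-methylbut-2-en-1-yl)phenyl]-4H-chromen-4-one, via dihydroflavonol 13 (not isolated)
Conditions: 30 % H2O2 (5 equiv), 2 M NaOH (5 equiv), MeOH/THF, 0 °C to rt, 4 h; then aq. NaH2PO4 to pH 6
Reagents that add atoms: hydrogen peroxide, OO
Why: Algar–Flynn–Oyamada reaction: phenoxide oxa-Michael closure with hydroxylation of the enolate by H2O2 gives racemic trans-13, which is oxidised in situ to the flavonol, so no stereocentre remains; a 6'-unsubstituted chalcone favours flavonol over aurone, and nucleophilic alkaline peroxide leaves the electron-rich prenyl alkene alone.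

Step 10
Reactants: 14 3-hydroxy-7-(methoxymethoxy)-6-methyl-2-[3,4-bis(methoxymethoxy)-2-(3-methylbut-2-en-1-yl)phenyl]-4H-chromen-4-one
Product: 15 2-[3,4-dihydroxy-2-(3-methylbut-2-en-1-yl)phenyl]-3,7-dihydroxy-6-methyl-4H-chromen-4-one
Conditions: 3 M aq. HCl/MeOH (1:5), 45 °C, 1–2 h, Ar; stop at full conversion
Reagents that add atoms: none
Why: Acid-catalysed transacetalisation to methanol removes the three aryl MOM ethers under conditions mild enough to avoid hydration or chroman formation at the prenyl group.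

**Compound list**
1 | 4-methylresorcinol (4-methylbenzene-1,3-diol) | Cc1ccc(O)cc1O | starting material
2 | 1-(2,4-dihydroxy-5-methylphenyl)ethan-1-one | CC(=O)c1cc(C)c(O)cc1O | intermediate
3 | 1-[2-hydroxy-4-(methoxymethoxy)-5-methylphenyl]ethan-1-one | CC(=O)c1cc(C)c(OCOC)cc1O | intermediate
4 | 3,4-dihydroxybenzaldehyde | O=Cc1ccc(O)c(O)c1 | starting material
5 | 3-hydroxy-4-(methoxymethoxy)benzaldehyde | COCOc1ccc(C=O)cc1O | intermediate
6 | 3-(allyloxy)-4-(methoxymethoxy)benzaldehyde | COCOc1ccc(C=O)cc1OCC=C | intermediate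
7 | 4-(methoxymethoxy)-5-oxo-6-(prop-2-en-1-yl)cyclohexa-1,3-diene-1-carbaldehyde (ortho-dienone, racemic, configuration not defined) | O=CC1=CC=C(OCOC)C(=O)C1CC=C | intermediate (not isolated)
8 | 2-allyl-3-hydroxy-4-(methoxymethoxy)benzaldehyde | COCOc1ccc(C=O)c(CC=C)c1O | intermediate
9 | 2-allyl-3,4-bis(methoxymethoxy)benzaldehyde | COCOc1ccc(C=O)c(CC=C)c1OCOC | intermediate
10 | 3,4-bis(methoxymethoxy)-2-(3-methylbut-2-en-1-yl)benzaldehyde | COCOc1ccc(C=O)c(CC=C(C)C)c1OCOC | intermediate
11 | 3-[3,4-bis(methoxymethoxy)-2-(3-methylbut-2-en-1-yl)phenyl]-3-hydroxy-1-[2-hydroxy-4-(methoxymethoxy)-5-methylphenyl]propan-1-one (aldol adduct, racemic, configuration not defined) | COCOc1cc(O)c(C(=O)CC(O)c2ccc(OCOC)c(OCOC)c2CC=C(C)C)cc1C | intermediate (not isolated)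
12 | (E)-1-[2-hydroxy-4-(methoxymethoxy)-5-methylphenyl]-3-[3,4-bis(methoxymethoxy)-2-(3-methylbut-2-en-1-yl)phenyl]prop-2-en-1-one | COCOc1cc(O)c(C(=O)/C=C/c2ccc(OCOC)c(OCOC)c2CC=C(C)C)cc1C | intermediate
13 | trans-3-hydroxy-7-(methoxymethoxy)-6-methyl-2-[3,4-bis(methoxymethoxy)-2-(3-methylbut-2-en-1-yl)phenyl]chroman-4-one (racemic; the 2R,3R enantiomer is drawn) | CC(C)=CCc1c(OCOC)c(OCOC)ccc1[C@@H]2[C@H](C(=O)c3cc(C)c(OCOC)cc3O2)O | intermediate (not isolated)
14 | 3-hydroxy-7-(methoxymethoxy)-6-methyl-2-[3,4-bis(methoxymethoxy)-2-(3-methylbut-2-en-1-yl)phenyl]-4H-chromen-4-one | COCOc1cc2oc(-c3ccc(OCOC)c(OCOC)c3CC=C(C)C)c(O)c(=O)c2cc1C | intermediate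
15 | 2-[3,4-dihydroxy-2-(3-methylbut-2-en-1-yl)phenyl]-3,7-dihydroxy-6-methyl-4H-chromen-4-one (CNP0154747.0) | CC(C)=CCc1c(-c2oc3cc(O)c(C)cc3c(=O)c2O)ccc(O)c1O | target

**Totals**
Total step count: 10.
Longest linear sequence: 8 steps (4 → 5 → 6 → 8 → 9 → 10 → 12 → 14 → 15; steps 3–10). The ring A branch (steps 1–2) joins at step 8.

**Three steps most likely to fail**

Step 9 (AFO oxidative cyclisation). The ortho-prenyl B-ring may slow the closure or divert material to aurone or Dakin-type products. Fallback: set out from chalcone 12 and separate ring closure from C-3 oxygenation. Heating 12 with catalytic I2 in DMSO (110 °C) closes and dehydrogenates it to 7-(methoxymethoxy)-6-methyl-2-[3,4-bis(methoxymethoxy)-2-(3-methylbut-2-en-1-yl)phenyl]-4H-chromen-4-one F2. Deprotonation at C-3 with LDA (THF, −78 °C) gives the 3-lithioflavone F3, which is trapped with B(OMe)3 as the dimethyl flavon-3-ylboronate F4. Oxidation of the C–B bond with alkaline H2O2 (no peracid, so the prenyl alkene is untouched) comes back to the route at 14.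

Step 10 (acidic MOM removal next to the prenyl group). The free 3'-OH can add to the protonated prenyl alkene to give a 2,2-dimethylchroman, or the alkene can be hydrated. Fallback: set out from allyl aldehyde 9 and make the prenyl alkene only after the acid step. Claisen–Schmidt condensation of 9 with 3 (KOH, EtOH) passes through the allyl aldol adduct F5 to the allyl chalcone F6. AFO oxidation (H2O2, NaOH) passes through the allyl dihydroflavonol F7 to the allyl tris-MOM flavonol F8. HCl/MeOH, harmless to a plain allyl group, gives the allyl tetrol F9. Ac2O/pyridine gives the allyl tetraacetate F10, and cross-metathesis with 2-methyl-2-butene (Grubbs II) gives the prenyl tetraacetate F11. Mild methanolysis (catalytic K2CO3, degassed MeOH, 0 °C, then neutralise) comes back to the route at 15.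

Step 3 (regioselective mono-MOM protection of the catechol). The 3-O-MOM isomer and the bis-MOM ether may form and have to be separated. Fallback: set out from 4 and reverse the order of O-functionalisation. The dianion (NaH, 2.2 equiv, DMSO) is alkylated with one equivalent of allyl bromide at the more nucleophilic 3-phenoxide (the one not conjugated with the aldehyde), giving 3-(allyloxy)-4-hydroxybenzaldehyde F1. MOM protection of the remaining 4-OH (MOMCl, K2CO3, acetone) comes back to the route at 6.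

**Further compounds**
F1 | step 3 | 3-(allyloxy)-4-hydroxybenzaldehyde | O=Cc1ccc(O)c(OCC=C)c1
F2 | step 9 | 7-(methoxymethoxy)-6-methyl-2-[3,4-bis(methoxymethoxy)-2-(3-methylbut-2-en-1-yl)phenyl]-4H-chromen-4-one | COCOc1cc2oc(-c3ccc(OCOC)c(OCOC)c3CC=C(C)C)cc(=O)c2cc1C
F3 | step 9 | 3-lithio derivative of F2 (3-lithioflavone) | [Li]c1c(-c2ccc(OCOC)c(OCOC)c2CC=C(C)C)oc2cc(OCOC)c(C)cc2c1=O
F4 | step 9 | dimethyl {7-(methoxymethoxy)-6-methyl-2-[3,4-bis(methoxymethoxy)-2-(3-methylbut-2-en-1-yl)phenyl]-4-oxo-4H-chromen-3-yl}boronate | COB(OC)c1c(-c2ccc(OCOC)c(OCOC)c2CC=C(C)C)oc2cc(OCOC)c(C)cc2c1=O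
F5 | step 10 | 3-[2-allyl-3,4-bis(methoxymethoxy)phenyl]-3-hydroxy-1-[2-hydroxy-4-(methoxymethoxy)-5-methylphenyl]propan-1-one (allyl aldol adduct, racemic, not isolated) | COCOc1cc(O)c(C(=O)CC(O)c2ccc(OCOC)c(OCOC)c2CC=C)cc1C
F6 | step 10 | (E)-3-[2-allyl-3,4-bis(methoxymethoxy)phenyl]-1-[2-hydroxy-4-(methoxymethoxy)-5-methylphenyl]prop-2-en-1-one (allyl chalcone) | COCOc1cc(O)c(C(=O)/C=C/c2ccc(OCOC)c(OCOC)c2CC=C)cc1C
F7 | step 10 | trans-2-[2-allyl-3,4-bis(methoxymethoxy)phenyl]-3-hydroxy-7-(methoxymethoxy)-6-methylchroman-4-one (allyl dihydroflavonol, racemic, 2R,3R drawn, not isolated) | C=CCc1c(OCOC)c(OCOC)ccc1[C@@H]2[C@H](C(=O)c3cc(C)c(OCOC)cc3O2)O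
F8 | step 10 | 2-[2-allyl-3,4-bis(methoxymethoxy)phenyl]-3-hydroxy-7-(methoxymethoxy)-6-methyl-4H-chromen-4-one (allyl tris-MOM flavonol) | COCOc1cc2oc(-c3ccc(OCOC)c(OCOC)c3CC=C)c(O)c(=O)c2cc1C
F9 | step 10 | 2-(2-allyl-3,4-dihydroxyphenyl)-3,7-dihydroxy-6-methyl-4H-chromen-4-one (allyl tetrol) | C=CCc1c(-c2oc3cc(O)c(C)cc3c(=O)c2O)ccc(O)c1O
F10 | step 10 | 2-(3,4-diacetoxy-2-allylphenyl)-6-methyl-4-oxo-4H-chromene-3,7-diyl diacetate (allyl tetraacetate) | C=CCc1c(-c2oc3cc(OC(C)=O)c(C)cc3c(=O)c2OC(C)=O)ccc(OC(C)=O)c1OC(C)=O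
F11 | step 10 | 2-[3,4-diacetoxy-2-(3-methylbut-2-en-1-yl)phenyl]-6-methyl-4-oxo-4H-chromene-3,7-diyl diacetate (prenyl tetraacetate) | CC(C)=CCc1c(-c2oc3cc(OC(C)=O)c(C)cc3c(=O)c2OC(C)=O)ccc(OC(C)=O)c1OC(C)=O
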